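Ring A (C4a, C5, C6, C7, C8, C8a) is cut into a four-carbon cyclobutenone and a two-carbon siloxyalkyne. One thermal benzannulation forms C8–C8a, C6–C7 and C4a–C8a and delivers the fully substituted ring, with oxygen at C5, C7 and C8a alternating with carbon at C6, C8 and C4a. Only the C8a oxygen, the future O1, emerges free. The precursors are a 2-prenyl-3-silyloxycyclobutenone and an ynol silyl ether that already carries the (R)-configured hydroxy-isopropenyl side chain. All other hydroxyls travel as silyl ethers, so the pyranone ring can close in one direction only and a single fluoride treatment ends the synthesis without acid.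

Key step: step 9

Remark: O5 is carried as a triisopropylsilyl ether, not an acetal, because protic acid at the end would add the neighbouring phenols across the prenyl and isopropenyl double bonds; ketene is taken as the gas from a laboratory acetone-pyrolysis generator, and the (R) sense of step 1 is assigned by analogy with the behaviour of this auxiliary toward α-branched aldehydes.

Step 1
Reactants: 1 methacrolein; 2 (1R)-2-hydroxy-1,2,2-triphenylethyl acetate ((R)-HYTRA)
Product: 4 (1R)-2-hydroxy-1,2,2-triphenylethyl (3R)-3-hydroxy-4-methylpent-4-enoate, via HYTRA dilithium enolate 3 (not isolated)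
Conditions: LiN(i-Pr)2 (2.1 equiv), THF, −78→0 °C; then 1, THF/2-methylbutane, −125 °C; aq NH4Cl; recrystallisation
Reagents that add atoms: none
Why: Acetate aldol addition of the doubly deprotonated HYTRA ester, in which the (R)-configured triphenylglycol auxiliary should steer the enolate to the aldehyde face that gives the (3R) carbinol, the sense it shows with α-branched aldehydes, while crystallisation of 4 should remove the minor diastereomer.

Step 2
Reactants: 4 (1R)-2-hydroxy-1,2,2-triphenylethyl (3R)-3-hydroxy-4-methylpent-4-enoate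
Product: 5 methyl (3R)-3-hydroxy-4-methylpent-4-enoate
Conditions: NaOMe (catalytic), MeOH, 0 °C→rt
Reagents that add atoms: methanol, CO
Why: Methoxide-catalysed transesterification releases the hindered auxiliary as its recoverable diol, and the cold, short reaction should leave the β-hydroxy ester stereocentre untouched.

Step 3
Reactants: 5 methyl (3R)-3-hydroxy-4-methylpent-4-enoate
Product: 6 methyl (3R)-3-(tert-butyldimethylsilyloxy)-4-methylpent-4-enoate
Conditions: t-BuMe2SiCl, imidazole, DMF, rt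
Reagents that add atoms: tert-butyldimethylsilyl chloride, CC(C)(C)[Si](C)(C)Cl
Why: Standard silylation of a secondary alcohol with a silyl chloride and imidazole, which masks the carbinol for the strongly basic step that follows.

Step 4
Reactants: 6 methyl (3R)-3-(tert-butyldimethylsilyloxy)-4-methylpent-4-enoate
Product: 9 (4R)-4-(tert-butyldimethylsilyloxy)-5-methyl-1-(triisopropylsilyloxy)hex-5-en-1-yne, via dibromoketone enolate 7 (not isolated), via lithium ynolate 8 (not isolated)
Conditions: CH2Br2, lithium 2,2,6,6-tetramethylpiperidide (LiTMP), THF, −78 °C; LiN(SiMe3)2; n-BuLi, −78→0 °C; i-Pr3SiOTf, −78 °C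
Reagents that add atoms: dibromomethane, BrCBr; triisopropylsilyl triflate, CC(C)[Si](C(C)C)(C(C)C)OS(=O)(=O)C(F)(F)F
Why: Kowalski ester homologation stopped at the ynolate stage, in which dibromomethyllithium adds to the ester, enolate 7 undergoes bromine–lithium exchange and 1,2-shift of the alkyl group to ynolate 8, and the bulky silyl triflate traps 8 on oxygen, while the stereocentre sits one carbon beyond the migrating methylene and is not touched.

Step 5
Reactants: 10 ethoxyacetylene; 11 1-bromo-3-methylbut-2-ene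
Product: 13 1-ethoxy-5-methylhex-4-en-1-yne, via lithium ethoxyacetylide 12 (not isolated)
Conditions: n-BuLi, THF, −78 °C; then 11, DMPU, −78 °C→rt
Reagents that add atoms: none
Why: SN2 alkylation of a lithium alkynide by a primary allylic bromide in a dipolar cosolvent, where the acetylide should attack the unhindered CH2 terminus and not the tertiary one.

Step 6
Reactants: 13 1-ethoxy-5-methylhex-4-en-1-yne
Product: 14 3-ethoxy-2-(3-methylbut-2-enyl)cyclobut-2-en-1-one
Conditions: ketene (gas), CH2Cl2, 0 °C→rt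
Reagents that add atoms: ketene, C=C=O
Why: Thermal [2+2] cycloaddition of ketene with an ynol ether, in which the nucleophilic prenyl-bearing alkyne carbon bonds to the ketene carbonyl carbon and so places the ethoxy group at C3 of the cyclobutenone.

Step 7
Reactants: 14 3-ethoxy-2-(3-methylbut-2-enyl)cyclobut-2-en-1-one
Product: 15 3-hydroxy-2-(3-methylbut-2-enyl)cyclobut-2-en-1-one
Conditions: 1 M HCl, THF, 0 °C→rt
Reagents that add atoms: water, O
Why: Acid hydrolysis of a vinylogous ester to the vinylogous acid (the enol of the 1,3-dione), mild enough at this dilution and temperature to leave the trisubstituted alkene alone.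

Step 8
Reactants: 15 3-hydroxy-2-(3-methylbut-2-enyl)cyclobut-2-en-1-one
Product: 16 2-(3-methylbut-2-enyl)-3-(triisopropylsilyloxy)cyclobut-2-en-1-one
Conditions: i-Pr3SiCl, Et3N, CH2Cl2, 0 °C; filtration, no aqueous work-up
Reagents that add atoms: triisopropylsilyl chloride, CC(C)[Si](Cl)(C(C)C)C(C)C
Why: O-silylation of a vinylogous carboxylic acid, which behaves like silyl ester formation, and because the 2-substituted dione is symmetric only one enol silyl ether can form.

Step 9
Reactants: 16 2-(3-methylbut-2-enyl)-3-(triisopropylsilyloxy)cyclobut-2-en-1-one; 9 (4R)-4-(tert-butyldimethylsilyloxy)-5-methyl-1-(triisopropylsilyloxy)hex-5-en-1-yne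
Product: 21 2-[(2R)-2-(tert-butyldimethylsilyloxy)-3-methylbut-3-enyl]-4-(3-methylbut-2-enyl)-3,5-bis(triisopropylsilyloxy)phenol, via vinylketene 17 (not isolated), via vinylcyclobutenone 18 (not isolated), via dienylketene 19 (not isolated), via cyclohexadienone 20 (not isolated)
Conditions: 9 (1.2 equiv), toluene (0.5 M), 80→115 °C, sealed tube, argon
Reagents that add atoms: none
Why: Thermal four-electron conrotatory opening of 16 gives vinylketene 17, whose ketene C=C adds the siloxyalkyne in a [2+2] cycloaddition (C8–C8a and C6–C7), and the resulting 4-vinylcyclobutenone 18 opens again to dienylketene 19. Ring A then closes by a six-electron disrotatory electrocyclization that joins C4a to C8a, and dienone 20 tautomerizes to the phenol. This is the Danheiser benzannulation of a cyclobutenone with a siloxyalkyne, here with a 3-oxygenated cyclobutenone, a less usual partner that should open more slowly and therefore gets the higher end temperature. The quaternary centre of 18 is transient, no new stereocentre survives, and the (R) carbinol carbon is a spectator. The step needs one regiochemistry in the [2+2] event, and the oxygen-polarized alkyne secures it, because its nucleophilic carbon, the one bearing the side chain, attacks the ketene carbonyl carbon, so the side chain ends ortho and the silyloxy group meta to the new hydroxyl. That hydroxyl on C8a is the only free one, which later fixes the direction of pyranone closure.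

Step 10
Reactants: 21 2-[(2R)-2-(tert-butyldimethylsilyloxy)-3-methylbut-3-enyl]-4-(3-methylbut-2-enyl)-3,5-bis(triisopropylsilyloxy)phenol
Product: 23 3-[(2R)-2-(tert-butyldimethylsilyloxy)-3-methylbut-3-enyl]-2-hydroxy-5-(3-methylbut-2-enyl)-4,6-bis(triisopropylsilyloxy)benzaldehyde, via salicyl alcohol 22 (not isolated)
Conditions: MgCl2, Et3N, (CH2O)n, MeCN, reflux; cold 10% citric acid
Reagents that add atoms: paraformaldehyde (as formaldehyde), C=O
Why: Casnati–Skattebøl ortho-formylation, in which the magnesium phenoxide delivers formaldehyde to the ortho carbon within a chelate and a second formaldehyde oxidises salicyl alcohol 22 by hydride transfer, C4a being the only unsubstituted ring carbon.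

Step 11
Reactants: 24 3,4-dihydroxybenzaldehyde
Product: 25 3,4-bis(triisopropylsilyloxy)benzaldehyde
Conditions: i-Pr3SiCl, imidazole, DMF, rt→50 °C
Reagents that add atoms: triisopropylsilyl chloride, CC(C)[Si](Cl)(C(C)C)C(C)C
Why: Silylation of both catechol hydroxyls with the hindered chlorosilane gives ethers that tolerate organomagnesium reagents and fall off with the others under fluoride at the end.

Step 12
Reactants: 25 3,4-bis(triisopropylsilyloxy)benzaldehyde
Product: 26 [3,4-bis(triisopropylsilyloxy)phenyl]methanol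
Conditions: NaBH4, MeOH/THF, 0 °C
Reagents that add atoms: none
Why: Borohydride reduction of an aryl aldehyde to the benzylic alcohol under conditions that hindered aryl silyl ethers tolerate.

Step 13
Reactants: 26 [3,4-bis(triisopropylsilyloxy)phenyl]methanol
Product: 28 4-(chloromethyl)-1,2-bis(triisopropylsilyloxy)benzene, via benzylic mesylate 27 (not isolated)
Conditions: MeSO2Cl, Et3N, CH2Cl2, 0 °C→rt
Reagents that add atoms: methanesulfonyl chloride, CS(=O)(=O)Cl
Why: Mesylation of the electron-rich benzylic alcohol followed by displacement of the very labile mesylate 27 by the chloride of the ammonium salt, a nucleophilic substitution that needs no acid.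

Step 14
Reactants: 23 3-[(2R)-2-(tert-butyldimethylsilyloxy)-3-methylbut-3-enyl]-2-hydroxy-5-(3-methylbut-2-enyl)-4,6-bis(triisopropylsilyloxy)benzaldehyde; 28 4-(chloromethyl)-1,2-bis(triisopropylsilyloxy)benzene
Product: 30 2-[3,4-bis(triisopropylsilyloxy)phenyl]-1-{3-[(2R)-2-(tert-butyldimethylsilyloxy)-3-methylbut-3-enyl]-2-hydroxy-5-(3-methylbut-2-enyl)-4,6-bis(triisopropylsilyloxy)phenyl}ethan-1-ol (both carbinol epimers), via benzylic Grignard reagent 29 (not isolated)
Conditions: 28, Mg turnings, THF, 0 °C (slow addition, 2.5 equiv); then 23, THF, −78→−20 °C; aq NH4Cl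
Reagents that add atoms: none
Why: Grignard addition to an aldehyde, in which the first equivalent deprotonates the phenol and the second attacks the chelated formyl group, the new carbinol centre forming as a mixture of epimers that is of no consequence because it is oxidised next, while the magnesium counter-ion and the low temperature should keep the neighbouring aryl silyl ether from migrating.

Step 15
Reactants: 30 2-[3,4-bis(triisopropylsilyloxy)phenyl]-1-{3-[(2R)-2-(tert-butyldimethylsilyloxy)-3-methylbut-3-enyl]-2-hydroxy-5-(3-methylbut-2-enyl)-4,6-bis(triisopropylsilyloxy)phenyl}ethan-1-ol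
Product: 31 2-[3,4-bis(triisopropylsilyloxy)phenyl]-1-{3-[(2R)-2-(tert-butyldimethylsilyloxy)-3-methylbut-3-enyl]-2-hydroxy-5-(3-methylbut-2-enyl)-4,6-bis(triisopropylsilyloxy)phenyl}ethan-1-one
Conditions: MnO2 (activated, excess), CH2Cl2, rt
Reagents that add atoms: none
Why: MnO2 oxidation of a benzylic alcohol, a surface-bound process that is selective for benzylic and allylic carbinols, spares isolated alkenes and silyl ethers, and finds no free ring position for phenol coupling on the fully substituted ring A.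

Step 16
Reactants: 31 2-[3,4-bis(triisopropylsilyloxy)phenyl]-1-{3-[(2R)-2-(tert-butyldimethylsilyloxy)-3-methylbut-3-enyl]-2-hydroxy-5-(3-methylbut-2-enyl)-4,6-bis(triisopropylsilyloxy)phenyl}ethan-1-one
Product: 33 3-[3,4-bis(triisopropylsilyloxy)phenyl]-8-[(2R)-2-(tert-butyldimethylsilyloxy)-3-methylbut-3-enyl]-6-(3-methylbut-2-enyl)-5,7-bis(triisopropylsilyloxy)-4H-chromen-4-one, via enaminone 32 (not isolated)
Conditions: Me2NCH(OMe)2, toluene, 85 °C
Reagents that add atoms: N,N-dimethylformamide dimethyl acetal, COC(OC)N(C)C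
Why: Condensation of the activated methylene with the formamide acetal gives enaminone 32, and the C8a hydroxyl, the only free phenol, then adds to the enamine carbon and expels dimethylamine (the deoxybenzoin route to isoflavones), so ring C can close in one direction only and no hydroxyl is exposed to methylation by the acetal.

Step 17
Reactants: 33 3-[3,4-bis(triisopropylsilyloxy)phenyl]-8-[(2R)-2-(tert-butyldimethylsilyloxy)-3-methylbut-3-enyl]-6-(3-methylbut-2-enyl)-5,7-bis(triisopropylsilyloxy)-4H-chromen-4-one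
Product: 34 3-(3,4-dihydroxyphenyl)-5,7-dihydroxy-8-[(2R)-2-hydroxy-3-methylbut-3-enyl]-6-(3-methylbut-2-enyl)-4H-chromen-4-one
Conditions: Bu4NF (8 equiv), AcOH (4 equiv), THF, 0 °C→rt, argon; pH 5 buffer
Reagents that add atoms: none
Why: Fluoride-mediated cleavage of all five silicon–oxygen bonds, buffered with acetic acid so that the polyphenolate and the pyranone are not exposed to strong base and free of the protic acid that would add the phenols across the prenyl and isopropenyl double bonds; the carbinol stereocentre is not involved.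

Compound list

1 | methacrolein (2-methylprop-2-enal) | C=C(C)C=O | starting material
2 | (1R)-2-hydroxy-1,2,2-triphenylethyl acetate ((R)-HYTRA) | CC(=O)O[C@H](c1ccccc1)C(O)(c1ccccc1)c1ccccc1 | starting material
3 | dilithium enolate of 2 (formed in situ) | [Li]OC(=C)O[C@H](c1ccccc1)C(O[Li])(c1ccccc1)c1ccccc1 | intermediate
4 | (1R)-2-hydroxy-1,2,2-triphenylethyl (3R)-3-hydroxy-4-methylpent-4-enoate | C=C(C)[C@H](O)CC(=O)O[C@H](c1ccccc1)C(O)(c1ccccc1)c1ccccc1 | intermediate
5 | methyl (3R)-3-hydroxy-4-methylpent-4-enoate | C=C(C)[C@H](O)CC(=O)OC | intermediate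
6 | methyl (3R)-3-(tert-butyldimethylsilyloxy)-4-methylpent-4-enoate | C=C(C)[C@H](O[Si](C)(C)C(C)(C)C)CC(=O)OC | intermediate
7 | lithium (4R)-1,1-dibromo-4-(tert-butyldimethylsilyloxy)-5-methylhexa-1,5-dien-2-olate (formed in situ) | C=C(C)[C@H](O[Si](C)(C)C(C)(C)C)CC(O[Li])=C(Br)Br | intermediate
8 | lithium (4R)-4-(tert-butyldimethylsilyloxy)-5-methylhex-5-en-1-yn-1-olate (formed in situ) | C=C(C)[C@H](O[Si](C)(C)C(C)(C)C)CC#CO[Li] | intermediate
9 | (4R)-4-(tert-butyldimethylsilyloxy)-5-methyl-1-(triisopropylsilyloxy)hex-5-en-1-yne | C=C(C)[C@H](O[Si](C)(C)C(C)(C)C)CC#CO[Si](C(C)C)(C(C)C)C(C)C | intermediate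
10 | ethoxyacetylene (ethoxyethyne) | C#COCC | starting material
11 | 1-bromo-3-methylbut-2-ene | CC(C)=CCBr | starting material
12 | lithium ethoxyacetylide (formed in situ) | [Li]C#COCC | intermediate
13 | 1-ethoxy-5-methylhex-4-en-1-yne | CCOC#CCC=C(C)C | intermediate
14 | 3-ethoxy-2-(3-methylbut-2-enyl)cyclobut-2-en-1-one | CCOC1=C(CC=C(C)C)C(=O)C1 | intermediate
15 | 3-hydroxy-2-(3-methylbut-2-enyl)cyclobut-2-en-1-one | CC(C)=CCC1=C(O)CC1=O | intermediate
16 | 2-(3-methylbut-2-enyl)-3-(triisopropylsilyloxy)cyclobut-2-en-1-one | CC(C)=CCC1=C(O[Si](C(C)C)(C(C)C)C(C)C)CC1=O | intermediate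
17 | 2-(3-methylbut-2-enyl)-3-(triisopropylsilyloxy)buta-1,3-dien-1-one (vinylketene, formed in situ) | C=C(O[Si](C(C)C)(C(C)C)C(C)C)C(CC=C(C)C)=C=O | intermediate
18 | 2-[(2R)-2-(tert-butyldimethylsilyloxy)-3-methylbut-3-enyl]-4-(3-methylbut-2-enyl)-3-(triisopropylsilyloxy)-4-[1-(triisopropylsilyloxy)ethenyl]cyclobut-2-en-1-one (formed in situ, both configurations at C4) | C=C(C)[C@H](O[Si](C)(C)C(C)(C)C)CC1=C(O[Si](C(C)C)(C(C)C)C(C)C)C(CC=C(C)C)(C(=C)O[Si](C(C)C)(C(C)C)C(C)C)C1=O | intermediate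
19 | 2-[(2R)-2-(tert-butyldimethylsilyloxy)-3-methylbut-3-enyl]-4-(3-methylbut-2-enyl)-3,5-bis(triisopropylsilyloxy)hexa-1,3,5-trien-1-one (dienylketene, formed in situ) | C=C(C)[C@H](O[Si](C)(C)C(C)(C)C)CC(=C=O)C(O[Si](C(C)C)(C(C)C)C(C)C)=C(CC=C(C)C)C(=C)O[Si](C(C)C)(C(C)C)C(C)C | intermediate
20 | 2-[(2R)-2-(tert-butyldimethylsilyloxy)-3-methylbut-3-enyl]-4-(3-methylbut-2-enyl)-3,5-bis(triisopropylsilyloxy)cyclohexa-2,4-dien-1-one (formed in situ) | C=C(C)[C@H](O[Si](C)(C)C(C)(C)C)CC1=C(O[Si](C(C)C)(C(C)C)C(C)C)C(CC=C(C)C)=C(O[Si](C(C)C)(C(C)C)C(C)C)CC1=O | intermediate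
21 | 2-[(2R)-2-(tert-butyldimethylsilyloxy)-3-methylbut-3-enyl]-4-(3-methylbut-2-enyl)-3,5-bis(triisopropylsilyloxy)phenol | C=C(C)[C@H](O[Si](C)(C)C(C)(C)C)Cc1c(O)cc(O[Si](C(C)C)(C(C)C)C(C)C)c(CC=C(C)C)c1O[Si](C(C)C)(C(C)C)C(C)C | intermediate
22 | 2-[(2R)-2-(tert-butyldimethylsilyloxy)-3-methylbut-3-enyl]-6-(hydroxymethyl)-4-(3-methylbut-2-enyl)-3,5-bis(triisopropylsilyloxy)phenol (formed in situ as its magnesium salt) | C=C(C)[C@H](O[Si](C)(C)C(C)(C)C)Cc1c(O)c(CO)c(O[Si](C(C)C)(C(C)C)C(C)C)c(CC=C(C)C)c1O[Si](C(C)C)(C(C)C)C(C)C | intermediate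
23 | 3-[(2R)-2-(tert-butyldimethylsilyloxy)-3-methylbut-3-enyl]-2-hydroxy-5-(3-methylbut-2-enyl)-4,6-bis(triisopropylsilyloxy)benzaldehyde | C=C(C)[C@H](O[Si](C)(C)C(C)(C)C)Cc1c(O)c(C=O)c(O[Si](C(C)C)(C(C)C)C(C)C)c(CC=C(C)C)c1O[Si](C(C)C)(C(C)C)C(C)C | intermediate
24 | 3,4-dihydroxybenzaldehyde | O=Cc1ccc(O)c(O)c1 | starting material
25 | 3,4-bis(triisopropylsilyloxy)benzaldehyde | O=Cc1ccc(O[Si](C(C)C)(C(C)C)C(C)C)c(O[Si](C(C)C)(C(C)C)C(C)C)c1 | intermediate
26 | [3,4-bis(triisopropylsilyloxy)phenyl]methanol | OCc1ccc(O[Si](C(C)C)(C(C)C)C(C)C)c(O[Si](C(C)C)(C(C)C)C(C)C)c1 | intermediate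
27 | 3,4-bis(triisopropylsilyloxy)benzyl methanesulfonate (formed in situ) | CS(=O)(=O)OCc1ccc(O[Si](C(C)C)(C(C)C)C(C)C)c(O[Si](C(C)C)(C(C)C)C(C)C)c1 | intermediate
28 | 4-(chloromethyl)-1,2-bis(triisopropylsilyloxy)benzene | ClCc1ccc(O[Si](C(C)C)(C(C)C)C(C)C)c(O[Si](C(C)C)(C(C)C)C(C)C)c1 | intermediate
29 | [3,4-bis(triisopropylsilyloxy)benzyl]magnesium chloride (formed in situ) | Cl[Mg]Cc1ccc(O[Si](C(C)C)(C(C)C)C(C)C)c(O[Si](C(C)C)(C(C)C)C(C)C)c1 | intermediate
30 | 2-[3,4-bis(triisopropylsilyloxy)phenyl]-1-{3-[(2R)-2-(tert-butyldimethylsilyloxy)-3-methylbut-3-enyl]-2-hydroxy-5-(3-methylbut-2-enyl)-4,6-bis(triisopropylsilyloxy)phenyl}ethan-1-ol (both epimers at the carbinol carbon) | C=C(C)[C@H](O[Si](C)(C)C(C)(C)C)Cc1c(O)c(C(O)Cc2ccc(O[Si](C(C)C)(C(C)C)C(C)C)c(O[Si](C(C)C)(C(C)C)C(C)C)c2)c(O[Si](C(C)C)(C(C)C)C(C)C)c(CC=C(C)C)c1O[Si](C(C)C)(C(C)C)C(C)C | intermediate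
31 | 2-[3,4-bis(triisopropylsilyloxy)phenyl]-1-{3-[(2R)-2-(tert-butyldimethylsilyloxy)-3-methylbut-3-enyl]-2-hydroxy-5-(3-methylbut-2-enyl)-4,6-bis(triisopropylsilyloxy)phenyl}ethan-1-one | C=C(C)[C@H](O[Si](C)(C)C(C)(C)C)Cc1c(O)c(C(=O)Cc2ccc(O[Si](C(C)C)(C(C)C)C(C)C)c(O[Si](C(C)C)(C(C)C)C(C)C)c2)c(O[Si](C(C)C)(C(C)C)C(C)C)c(CC=C(C)C)c1O[Si](C(C)C)(C(C)C)C(C)C | intermediate
32 | 2-[3,4-bis(triisopropylsilyloxy)phenyl]-1-{3-[(2R)-2-(tert-butyldimethylsilyloxy)-3-methylbut-3-enyl]-2-hydroxy-5-(3-methylbut-2-enyl)-4,6-bis(triisopropylsilyloxy)phenyl}-3-(dimethylamino)prop-2-en-1-one (formed in situ) | C=C(C)[C@H](O[Si](C)(C)C(C)(C)C)Cc1c(O)c(C(=O)C(=CN(C)C)c2ccc(O[Si](C(C)C)(C(C)C)C(C)C)c(O[Si](C(C)C)(C(C)C)C(C)C)c2)c(O[Si](C(C)C)(C(C)C)C(C)C)c(CC=C(C)C)c1O[Si](C(C)C)(C(C)C)C(C)C | intermediate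
33 | 3-[3,4-bis(triisopropylsilyloxy)phenyl]-8-[(2R)-2-(tert-butyldimethylsilyloxy)-3-methylbut-3-enyl]-6-(3-methylbut-2-enyl)-5,7-bis(triisopropylsilyloxy)-4H-chromen-4-one | C=C(C)[C@H](O[Si](C)(C)C(C)(C)C)Cc1c(O[Si](C(C)C)(C(C)C)C(C)C)c(CC=C(C)C)c(O[Si](C(C)C)(C(C)C)C(C)C)c2c(=O)c(-c3ccc(O[Si](C(C)C)(C(C)C)C(C)C)c(O[Si](C(C)C)(C(C)C)C(C)C)c3)coc12 | intermediate
34 | 3-(3,4-dihydroxyphenyl)-5,7-dihydroxy-8-[(2R)-2-hydroxy-3-methylbut-3-enyl]-6-(3-methylbut-2-enyl)-4H-chromen-4-one | C=C(C)[C@H](O)Cc1c(O)c(CC=C(C)C)c(O)c2c(=O)c(-c3ccc(O)c(O)c3)coc12 | target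

Total step count: 17. Longest linear sequence: 10 steps (steps 1, 2, 3, 4, 9, 10, 14, 15, 16, 17).

Steps most likely to fail

Step 9. The oxygen-stabilised cyclobutenone may open too slowly, so that the siloxyalkyne is lost to thermal rearrangement before it is captured. The silyl group may also pass from the vinylogous silyl ester to the new phenol, or the phenol may be acylated by the vinylketene. The fallback changes the class of the four-carbon partner and the end game, and sets out from 15. MeOCH2Cl and i-Pr2NEt in CH2Cl2 at 0 °C should give 3-(methoxymethoxy)-2-(3-methylbut-2-enyl)cyclobut-2-en-1-one F1. This acetal enol ether is closest to the alkoxycyclobutenones on which the benzannulation rests and is smaller next to the reacting carbons. Heating F1 with 9 as in step 9 should give 2-[(2R)-2-(tert-butyldimethylsilyloxy)-3-methylbut-3-enyl]-5-(methoxymethoxy)-4-(3-methylbut-2-enyl)-3-(triisopropylsilyloxy)phenol F2. The conditions of steps 10, 14, 15 and 16 then lead in turn to: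
- 3-[(2R)-2-(tert-butyldimethylsilyloxy)-3-methylbut-3-enyl]-2-hydroxy-6-(methoxymethoxy)-5-(3-methylbut-2-enyl)-4-(triisopropylsilyloxy)benzaldehyde F3;
- 2-[3,4-bis(triisopropylsilyloxy)phenyl]-1-{3-[(2R)-2-(tert-butyldimethylsilyloxy)-3-methylbut-3-enyl]-2-hydroxy-6-(methoxymethoxy)-5-(3-methylbut-2-enyl)-4-(triisopropylsilyloxy)phenyl}ethan-1-ol F4;
- 2-[3,4-bis(triisopropylsilyloxy)phenyl]-1-{3-[(2R)-2-(tert-butyldimethylsilyloxy)-3-methylbut-3-enyl]-2-hydroxy-6-(methoxymethoxy)-5-(3-methylbut-2-enyl)-4-(triisopropylsilyloxy)phenyl}ethan-1-one F5;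
- 3-[3,4-bis(triisopropylsilyloxy)phenyl]-8-[(2R)-2-(tert-butyldimethylsilyloxy)-3-methylbut-3-enyl]-5-(methoxymethoxy)-6-(3-methylbut-2-enyl)-7-(triisopropylsilyloxy)-4H-chromen-4-one F6.

The acetal is then removed without protic acid by Me3SiOTf and 2,2′-bipyridyl in MeCN at 0 °C followed by water. This should give 3-[3,4-bis(triisopropylsilyloxy)phenyl]-8-[(2R)-2-(tert-butyldimethylsilyloxy)-3-methylbut-3-enyl]-5-hydroxy-6-(3-methylbut-2-enyl)-7-(triisopropylsilyloxy)-4H-chromen-4-one F7 with every silyl ether in place. The conditions of step 17 bring F7 back to the route at 34.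

Step 4. The ester may be enolised in competition with carbenoid addition, the β-silyloxy group may be eliminated under the excess of strong base, or the rearrangement to the ynolate may stay incomplete. The fallback sets out from 6 and avoids the carbenoid altogether. i-Bu2AlH in CH2Cl2 at −78 °C should give (3R)-3-(tert-butyldimethylsilyloxy)-4-methylpent-4-enal F8. Seyferth–Gilbert homologation with the Ohira–Bestmann reagent (dimethyl (1-diazo-2-oxopropyl)phosphonate, K2CO3, MeOH, 0 °C→rt) should give tert-butyl(dimethyl){[(3R)-2-methylhex-1-en-5-yn-3-yl]oxy}silane F9. Deprotonation of F9 with n-BuLi, oxidation of the lithium acetylide to the same ynolate 8 with LiOO-t-Bu (from t-BuOOH and LiN(SiMe3)2, THF, −78→0 °C) and trapping with i-Pr3SiOTf return to the route at 9.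

Step 15. The oxidant may attack the electron-rich free phenol ring, or the ortho-hydroxy benzylic alcohol may lose water toward a quinone methide before it is oxidised. The fallback replaces the external oxidant by an Oppenauer hydride transfer and sets out from 23 and the Grignard reagent 29. After the addition of step 14 the magnesium alkoxide is not quenched but treated in the same flask with benzaldehyde (3 equiv, THF, 0 °C→rt). The carbinol hydrogen should pass to benzaldehyde through a magnesium-bound six-membered transition state, and aqueous NH4Cl work-up should deliver the deoxybenzoin directly. The route is rejoined at 31, and this fallback makes no new compound (entry F0).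

Further compounds

F1 | step 9 | 3-(methoxymethoxy)-2-(3-methylbut-2-enyl)cyclobut-2-en-1-one | COCOC1=C(CC=C(C)C)C(=O)C1
F2 | step 9 | 2-[(2R)-2-(tert-butyldimethylsilyloxy)-3-methylbut-3-enyl]-5-(methoxymethoxy)-4-(3-methylbut-2-enyl)-3-(triisopropylsilyloxy)phenol | C=C(C)[C@H](O[Si](C)(C)C(C)(C)C)Cc1c(O)cc(OCOC)c(CC=C(C)C)c1O[Si](C(C)C)(C(C)C)C(C)C
F3 | step 9 | 3-[(2R)-2-(tert-butyldimethylsilyloxy)-3-methylbut-3-enyl]-2-hydroxy-6-(methoxymethoxy)-5-(3-methylbut-2-enyl)-4-(triisopropylsilyloxy)benzaldehyde | C=C(C)[C@H](O[Si](C)(C)C(C)(C)C)Cc1c(O)c(C=O)c(OCOC)c(CC=C(C)C)c1O[Si](C(C)C)(C(C)C)C(C)C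
F4 | step 9 | 2-[3,4-bis(triisopropylsilyloxy)phenyl]-1-{3-[(2R)-2-(tert-butyldimethylsilyloxy)-3-methylbut-3-enyl]-2-hydroxy-6-(methoxymethoxy)-5-(3-methylbut-2-enyl)-4-(triisopropylsilyloxy)phenyl}ethan-1-ol (both carbinol epimers) | C=C(C)[C@H](O[Si](C)(C)C(C)(C)C)Cc1c(O)c(C(O)Cc2ccc(O[Si](C(C)C)(C(C)C)C(C)C)c(O[Si](C(C)C)(C(C)C)C(C)C)c2)c(OCOC)c(CC=C(C)C)c1O[Si](C(C)C)(C(C)C)C(C)C
F5 | step 9 | 2-[3,4-bis(triisopropylsilyloxy)phenyl]-1-{3-[(2R)-2-(tert-butyldimethylsilyloxy)-3-methylbut-3-enyl]-2-hydroxy-6-(methoxymethoxy)-5-(3-methylbut-2-enyl)-4-(triisopropylsilyloxy)phenyl}ethan-1-one | C=C(C)[C@H](O[Si](C)(C)C(C)(C)C)Cc1c(O)c(C(=O)Cc2ccc(O[Si](C(C)C)(C(C)C)C(C)C)c(O[Si](C(C)C)(C(C)C)C(C)C)c2)c(OCOC)c(CC=C(C)C)c1O[Si](C(C)C)(C(C)C)C(C)C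
F6 | step 9 | 3-[3,4-bis(triisopropylsilyloxy)phenyl]-8-[(2R)-2-(tert-butyldimethylsilyloxy)-3-methylbut-3-enyl]-5-(methoxymethoxy)-6-(3-methylbut-2-enyl)-7-(triisopropylsilyloxy)-4H-chromen-4-one | C=C(C)[C@H](O[Si](C)(C)C(C)(C)C)Cc1c(O[Si](C(C)C)(C(C)C)C(C)C)c(CC=C(C)C)c(OCOC)c2c(=O)c(-c3ccc(O[Si](C(C)C)(C(C)C)C(C)C)c(O[Si](C(C)C)(C(C)C)C(C)C)c3)coc12
F7 | step 9 | 3-[3,4-bis(triisopropylsilyloxy)phenyl]-8-[(2R)-2-(tert-butyldimethylsilyloxy)-3-methylbut-3-enyl]-5-hydroxy-6-(3-methylbut-2-enyl)-7-(triisopropylsilyloxy)-4H-chromen-4-one | C=C(C)[C@H](O[Si](C)(C)C(C)(C)C)Cc1c(O[Si](C(C)C)(C(C)C)C(C)C)c(CC=C(C)C)c(O)c2c(=O)c(-c3ccc(O[Si](C(C)C)(C(C)C)C(C)C)c(O[Si](C(C)C)(C(C)C)C(C)C)c3)coc12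
F8 | step 4 | (3R)-3-(tert-butyldimethylsilyloxy)-4-methylpent-4-enal | C=C(C)[C@H](O[Si](C)(C)C(C)(C)C)CC=O
F9 | step 4 | tert-butyl(dimethyl){[(3R)-2-methylhex-1-en-5-yn-3-yl]oxy}silane | C=C(C)[C@H](O[Si](C)(C)C(C)(C)C)CC#C
F0 | step 15 | none | none
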